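Readings and results were computed with constants of no real substance, and the scatter is random.

3.44 M⁻¹ is the mean, over the runs teal, green and ochre, of the exposure per charge, ln(charged [electrophile]/[electrophile]) divided by the charged [nucleophile], at 30.0 min. This is the pseudo-first-order logarithm, scaled by the charge. The runs give 3.36 M⁻¹ to 3.51 M⁻¹, though their [nucleophile] differs by a factor of 1.35.

| flask | electrophile | nucleophile | remark | time |
|---|---|---|---|---|
| teal | 0.11 M | 0.20 M | run made earlier |  |
| green | 0.11 M | 0.21 M | run made earlier |  |
| ochre | 0.11 M | 0.27 M | run made earlier |  |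
| west | 0.11 M | 0.170 M |  | 40 min |
| east | 0.11 M | 0.250 M |  | 40 min |

- teal (time / min: electrophile / %, target / %): 6.00: 76.6, 23.8; 12.0: 65.0, 34.3; 15.0: 61.0, 38.1; 25.0: 51.3, 46.7; 30.0: 49.6, 48.3
- green (time / min: electrophile / %, target / %): 2.50: 87.3, 13.4; 8.00: 70.6, 29.0; 12.0: 64.9, 36.0; 20.0: 54.7, 44.5; 30.0: 48.3, 49.4
- ochre (time / min: electrophile / %, target / %): 6.00: 70.9, 29.3; 12.0: 56.5, 41.8; 15.0: 52.0, 46.8; 25.0: 42.9, 54.7; 30.0: 40.4, 56.4

(scatter of a reading: 0.5 percentage points)

- the analysis behind the earlier runs scatters by 0.5 percentage points, standard deviation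

* part of the electrophile that has reacted at the end, west
* part of the electrophile that has reacted at the end, east
* what raising the concentration of nucleophile from its lowest to its highest value here does to the part of the electrophile that has reacted (changes below 5 percentage points count as none) (no change / it rises / it falls)

The electrophile falls at every reading, so this mean serves as the floor for the exposure at 40 min:

west: 1 − exp(−3.44 M⁻¹ × 0.170 M) = 44.3 %
east: 1 − exp(−3.44 M⁻¹ × 0.250 M) = 57.7 %

The ceiling comes from the slowing. The exposure of the green run rose at 0.102 M⁻¹ min⁻¹ from 12.0 min to 20.0 min, then at 0.0593 M⁻¹ min⁻¹ up to 30.0 min. Repeating that latest step unchanged over the remaining 10.0 min therefore overshoots, and gives 4.04 M⁻¹: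

west: 49.6 %
east: 63.5 %

The two brackets stand 8.1 percentage points apart, so by this reckoning conversion rises.

The forecast, for which “the data can't separate them well”, says 49 % (45 % to 53 %) and 62 % (58 % to 66 %), with it rises, and both values lie inside the brackets.

The flask gives 49.1 % in west and 61.5 % in east, a change of 12 points: it rises.

    electrophile + nucleophile → acid set free + target (k = 0.00490 M⁻¹ s⁻¹)
    nucleophile + acid set free ⇌ protonated nucleophile, settled at all times (K = 40000 M⁻¹)
    2 nucleophile → homo dimer (k = 0.00190 M⁻¹ s⁻¹)
    target → over-reaction product (k = 4.30 × 10⁻⁵ s⁻¹)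

At 40 min, west keeps 11 % of its nucleophile free against 51 % of its electrophile. The exposures per charge come to 3.98 M⁻¹ in west and 3.82 M⁻¹ in east, both between floor and ceiling.

The second flask is east left until 60.0 min. Its floor is 61.5 %. The remaining 20.0 min is twice the span since 30.0 min, so the ceiling is 68.2 %. The flask gives 66.2 %.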